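**Retrosynthetic overview**
1. Target ⇐ its C2'-O-triethylsilyl ether ⇐ ring C4–C1' bond, made by a chelation-controlled zinc aldol between the dearomatised gem-diprenyl acyl-triketone and a chiral-pool α-silyloxy aldehyde. C2' is bought and C1' is set in the C–C bond-forming step; the usual plan (asymmetric dihydroxylation of an aryl alkene, then protection and late prenylation) is not used.
2. gem-Diprenyl triketone ⇐ alkylative dearomatisation of phlorisobutyrophenone ⇐ Friedel–Crafts acylation of phloroglucinol.
3. Aldehyde ⇐ (S)-2-hydroxy-3-methylbutanoic acid by esterification, silylation and half-reduction.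
4. Rings: the single six-membered carbocycle is not constructed; it is bought as phloroglucinol and dearomatised in the second step.

Assumption: the target is one enol tautomer of a β-triketone, so all ring compounds are written in that same tautomer; phloroglucinol, isobutyryl chloride, prenyl bromide and (S)-2-hydroxy-3-methylbutanoic acid are bought.

**Route**

Step 1
Reactants: 1 phloroglucinol (benzene-1,3,5-triol); 2 isobutyryl chloride (2-methylpropanoyl chloride)
Product: 3 phlorisobutyrophenone [2-methyl-1-(2,4,6-trihydroxyphenyl)propan-1-one]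
Conditions: AlCl3 (4 equiv), PhNO2, 65 °C; ice/aq. HCl
Reagents that add atoms: none
Why: Friedel–Crafts acylation of the highly activated arene stops at mono-acylation because the AlCl3-chelated aryl ketone deactivates the ring; no stereocentre is formed.

Step 2
Reactants: 3 phlorisobutyrophenone; 4 prenyl bromide (1-bromo-3-methylbut-2-ene, 2.1 equiv)
Product: 6 3,5-dihydroxy-2-(2-methylpropanoyl)-6,6-bis(3-methylbut-2-en-1-yl)cyclohexa-2,4-dien-1-one, via 3-prenylphlorisobutyrophenone 5 (not isolated)
Conditions: 10% aq. KOH, 0 °C, 2 h; then 2 M HCl to pH 3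
Reagents that add atoms: none
Why: Alkylative dearomatisation (C-alkylation of the ambident phloroglucinolate in water, where hydrogen bonding shields oxygen): the first prenyl group enters a free ring carbon to give 5, and the second adds to the same, now more electron-rich carbon to give the conjugated β-triketone 6 (about 30% expected after separation from the 3,5-diprenyl and triprenyl by-products); no stereocentre is formed.

Step 3
Reactants: 7 (S)-2-hydroxy-3-methylbutanoic acid
Product: 8 methyl (S)-2-hydroxy-3-methylbutanoate
Conditions: MeOH, cat. H2SO4, reflux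
Reagents that add atoms: methanol, CO
Why: Fischer esterification under acid catalysis does not enolise the α-hydroxy acid, so the C2 stereocentre is untouched.

Step 4
Reactants: 8 methyl (S)-2-hydroxy-3-methylbutanoate
Product: 9 methyl (S)-3-methyl-2-(triethylsilyloxy)butanoate
Conditions: TESCl, imidazole, CH2Cl2, 0 °C → rt
Reagents that add atoms: chlorotriethylsilane (TESCl), CC[Si](Cl)(CC)CC
Why: Imidazole-promoted silylation of a secondary alcohol; the small TES ether is chosen because it can still take part in chelation and is removed at the end by buffered fluoride, and the configuration is untouched.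

Step 5
Reactants: 9 methyl (S)-3-methyl-2-(triethylsilyloxy)butanoate
Product: 11 (S)-3-methyl-2-(triethylsilyloxy)butanal, via diisobutylaluminium hemiacetal 10 (not isolated)
Conditions: i-Bu2AlH (1.1 equiv), CH2Cl2, −78 °C; MeOH, then aq. KNaC4H4O6
Reagents that add atoms: none
Why: Partial ester reduction at −78 °C stops at the tetrahedral hemiacetal 10, which is stabilised by coordination to the α-silyloxy oxygen and releases the aldehyde only on work-up; the non-basic conditions leave the α-stereocentre intact, and 11 is used at once.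

Step 6
Reactants: 6 3,5-dihydroxy-2-(2-methylpropanoyl)-6,6-bis(3-methylbut-2-en-1-yl)cyclohexa-2,4-dien-1-one; 11 (S)-3-methyl-2-(triethylsilyloxy)butanal (1.3 equiv)
Product: 14 3,5-dihydroxy-4-[(1S,2S)-1-hydroxy-3-methyl-2-(triethylsilyloxy)butyl]-2-(2-methylpropanoyl)-6,6-bis(3-methylbut-2-en-1-yl)cyclohexa-2,4-dien-1-one, via bis(ethylzinc) dienolate 12 (not isolated), via bis(ethylzinc) aldolate 13 (not isolated)
Conditions: Et2Zn (2.0 equiv), CH2Cl2, −20 °C, 30 min; then 11, −78 → −30 °C; aq. NaH2PO4
Reagents that add atoms: none
Why: Proposed new method: the ethylzinc-oxygen unit beside the only unsubstituted ring carbon of 12 is an alkylzinc–X type Lewis acid, a class known to chelate α-silyloxy aldehydes and override Felkin control, so it should bind the C=O and OTES oxygens of 11 in a five-membered chelate and deliver ring C4 through a closed six-membered aldol transition state to the aldehyde face anti to the isopropyl group, giving the 1',2'-syn (1'S,2'S) aldolate 13, which is held as a chelate and so does not dehydrate to the alkylidene triketone before the mildly acidic quench; the closest known reactions are chelation-controlled organozinc additions to α-silyloxy aldehydes, the ortho-hydroxyalkylation of magnesium phenolates with α-alkoxy aldehydes, and the aldol first stage of the Knoevenagel reaction of cyclic 1,3-diones.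

Step 7
Reactants: 14 3,5-dihydroxy-4-[(1S,2S)-1-hydroxy-3-methyl-2-(triethylsilyloxy)butyl]-2-(2-methylpropanoyl)-6,6-bis(3-methylbut-2-en-1-yl)cyclohexa-2,4-dien-1-one
Product: 15 3,5-dihydroxy-4-[(1S,2S)-1,2-dihydroxy-3-methylbutyl]-2-(2-methylpropanoyl)-6,6-bis(3-methylbut-2-en-1-yl)cyclohexa-2,4-dien-1-one (target)
Conditions: HF·pyridine, pyridine, THF, 0 °C
Reagents that add atoms: none
Why: Fluoride-driven cleavage of the secondary TES ether (Si–F bond formation) under pyridine-buffered conditions that are too mild to ionise the C1' carbinol or cyclise the prenyl groups and not basic enough for retro-aldol; both stereocentres are untouched.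

**Compound list**
1 | phloroglucinol (benzene-1,3,5-triol) | Oc1cc(O)cc(O)c1 | starting material
2 | isobutyryl chloride (2-methylpropanoyl chloride) | CC(C)C(=O)Cl | starting material
3 | phlorisobutyrophenone, 2-methyl-1-(2,4,6-trihydroxyphenyl)propan-1-one | CC(C)C(=O)c1c(O)cc(O)cc1O | intermediate
4 | prenyl bromide (1-bromo-3-methylbut-2-ene) | CC(C)=CCBr | starting material
5 | 3-prenylphlorisobutyrophenone, 2-methyl-1-[2,4,6-trihydroxy-3-(3-methylbut-2-en-1-yl)phenyl]propan-1-one | CC(C)=CCc1c(O)cc(O)c(C(=O)C(C)C)c1O | intermediate (not isolated)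
6 | 3,5-dihydroxy-2-(2-methylpropanoyl)-6,6-bis(3-methylbut-2-en-1-yl)cyclohexa-2,4-dien-1-one | CC(C)=CCC1(CC=C(C)C)C(=O)C(C(=O)C(C)C)=C(O)C=C1O | intermediate
7 | (S)-2-hydroxy-3-methylbutanoic acid | CC(C)[C@H](O)C(=O)O | starting material
8 | methyl (S)-2-hydroxy-3-methylbutanoate | CC(C)[C@H](O)C(=O)OC | intermediate
9 | methyl (S)-3-methyl-2-(triethylsilyloxy)butanoate | CC(C)[C@H](O[Si](CC)(CC)CC)C(=O)OC | intermediate
10 | diisobutylaluminium hemiacetal, [(2S)-1-methoxy-3-methyl-2-(triethylsilyloxy)butoxy]bis(2-methylpropyl)aluminium | CC(C)[C@H](O[Si](CC)(CC)CC)C(OC)O[Al](CC(C)C)CC(C)C | intermediate (not isolated)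
11 | (S)-3-methyl-2-(triethylsilyloxy)butanal | CC(C)[C@H](O[Si](CC)(CC)CC)C=O | intermediate
12 | bis(ethylzinc) dienolate of 6 (ethylzinc on the C3 and C5 oxygens) | CC(C)=CCC1(CC=C(C)C)C(=O)C(C(=O)C(C)C)=C(O[Zn]CC)C=C1O[Zn]CC | intermediate (not isolated)
13 | bis(ethylzinc) aldolate (ethylzinc on the C3 and C1' oxygens, 1'S,2'S) | CC(C)=CCC1(CC=C(C)C)C(=O)C(C(=O)C(C)C)=C(O[Zn]CC)C([C@H](O[Zn]CC)[C@@H](O[Si](CC)(CC)CC)C(C)C)=C1O | intermediate (not isolated)
14 | 3,5-dihydroxy-4-[(1S,2S)-1-hydroxy-3-methyl-2-(triethylsilyloxy)butyl]-2-(2-methylpropanoyl)-6,6-bis(3-methylbut-2-en-1-yl)cyclohexa-2,4-dien-1-one | CC(C)=CCC1(CC=C(C)C)C(=O)C(C(=O)C(C)C)=C(O)C([C@H](O)[C@@H](O[Si](CC)(CC)CC)C(C)C)=C1O | intermediate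
15 | 3,5-dihydroxy-4-[(1S,2S)-1,2-dihydroxy-3-methylbutyl]-2-(2-methylpropanoyl)-6,6-bis(3-methylbut-2-en-1-yl)cyclohexa-2,4-dien-1-one | CC(C)=CCC1(CC=C(C)C)C(=O)C(C(=O)C(C)C)=C(O)C([C@H](O)[C@@H](O)C(C)C)=C1O | target

**Totals**
Total step count: 7. Longest linear sequence: 5 steps (7 → 8 → 9 → 11 → 14 → 15); the other branch (1 → 3 → 6) is 2 steps.

**Three steps most likely to fail, with fallbacks**

Step 6 is the proposed zinc aldol. It may give poor conversion, the wrong facial selectivity if the TES oxygen does not chelate, or dehydration of the aldolate. The fallback makes the C4–C1' bond on the aromatic ring and dearomatises last; ortho-hydroxyalkylation of magnesium phenolates by aldehydes is established, and an aromatic adduct cannot dehydrate without losing aromaticity. It sets out from 3. Compound 3 is converted with EtMgBr (3 equiv, Et2O/CH2Cl2, 0 °C) into its bromomagnesium phenolate and treated with 11 (−20 °C → rt). This gives 2-methyl-1-[2,4,6-trihydroxy-3-[(1S,2S)-1-hydroxy-3-methyl-2-(triethylsilyloxy)butyl]phenyl]propan-1-one F1; any 1'-epimer is removed by chromatography at this stable aromatic stage. F1 has a single free ring carbon and is gem-diprenylated there with 4 (2.1 equiv) in 10% aq. KOH at 0 °C, which brings the route back at 14.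

Step 2 is the gem-diprenylation. It competes with 3,5-di- and tri-prenylation, so yield and separation are the risk. The fallback builds the ring from acyclic pieces so that the gem-diprenyl carbon is fixed from the start. It sets out from 4. Dimethyl malonate is dialkylated with 4 (NaH, THF/DMF) to dimethyl 2,2-bis(3-methylbut-2-en-1-yl)propanedioate F2. The dianion of commercial 5-methylhexane-2,4-dione (LiN(i-Pr)2, 3 equiv, THF, −78 → 0 °C) is acylated at its terminal methyl carbon by F2 to give methyl 8-methyl-2,2-bis(3-methylbut-2-en-1-yl)-3,5,7-trioxononanoate F3. Mg(OMe)2 in MeOH at reflux then closes the ring by Claisen (Dieckmann-type) condensation of C6 onto the remaining ester; the non-enolisable C2 rules out the competing aldol mode. Acidification returns the route at 6.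

Step 7 is the final desilylation. The product is a β-hydroxy enol-triketone that can dehydrate, undergo retro-aldol or cyclise under acid or base. The fallback removes the silyl group before the coupling, so no deprotection is run on the final skeleton. It sets out from 11. AcOH/THF/H2O (0 °C → rt) gives (S)-2-hydroxy-3-methylbutanal F4, which is stored as its hemiacetal dimer (3S,6S)-3,6-di(propan-2-yl)-1,4-dioxane-2,5-diol F5. F5 (0.6 equiv) is added to 12 prepared from 6 with 3.0 equiv of Et2Zn in CH2Cl2/THF. There the dimer opens and the α-oxygen is held as an ethylzinc alkoxide inside the same five-membered chelate. Work-up with aq. NaH2PO4 gives 15 directly.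

**Further compounds**
F1 | step 6 | 2-methyl-1-[2,4,6-trihydroxy-3-[(1S,2S)-1-hydroxy-3-methyl-2-(triethylsilyloxy)butyl]phenyl]propan-1-one | CC(C)C(=O)c1c(O)cc(O)c([C@H](O)[C@@H](O[Si](CC)(CC)CC)C(C)C)c1O
F2 | step 2 | dimethyl 2,2-bis(3-methylbut-2-en-1-yl)propanedioate | COC(=O)C(CC=C(C)C)(CC=C(C)C)C(=O)OC
F3 | step 2 | methyl 8-methyl-2,2-bis(3-methylbut-2-en-1-yl)-3,5,7-trioxononanoate | COC(=O)C(CC=C(C)C)(CC=C(C)C)C(=O)CC(=O)CC(=O)C(C)C
F4 | step 7 | (S)-2-hydroxy-3-methylbutanal | CC(C)[C@H](O)C=O
F5 | step 7 | (3S,6S)-3,6-di(propan-2-yl)-1,4-dioxane-2,5-diol | CC(C)[C@@H]1OC(O)[C@H](C(C)C)OC1O
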